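(All runs stem from a simulated flask with made-up constants; the scatter is artificial.)

Z, the complex with one ligand exchanged, is the wanted product of this flask of X and D, and the question is whether it is still gaining at the asked time.

| flask | X | D | remark | time |
|---|---|---|---|---|
| south-west | 0.23 M | 2 equiv | run made earlier |  |
| north | 0.35 M | 2 equiv | run made earlier |  |
| east | 0.46 M | 4 equiv | run made earlier |  |
| flask | 0.46 M | 2.00 equiv |  | 12 min |

- south-west (time / min: Z / %, E / %, X / %): 0.667: 38, 6, 59; 2.00: 58, 10, 32; 3.00: 59, 7, 25; 5.00: 68, 14, 18; 8.00: 63, 11, 14
- north (time / min: Z / %, E / %, X / %): 1.33: 55, 13, 30; 3.00: 66, 14, 23; 4.00: 65, 18, 11; 6.00: 66, 14, 12; 8.00: 66, 16, 13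
- east (time / min: Z / %, E / %, X / %): 0.500: 61, 17, 22; 1.00: 57, 29, 9; 2.00: 51, 42, 3; 4.00: 45, 39, 4; 8.00: 37, 32, 4

(readings scatter by 2 percentage points)

1. equivalents of D to X, everything else as given, that leave most Z at 12 min
2. the amount of Z then, in percent of the X charged
3. the amount of Z with the amounts as given

- what is said of L includes Q
- Q is a solid; its amount is given per volume of the solution
- on the list of suspects stand: Z + D <-> L + E; X + D <-> L + Z; Q <-> L; L + E -> J

Turned round, the question reads: with E steady, for Z still to rise at 12 min, X would have to fall faster than the pool of X, Z and E loses material to J. The east run shows that loss as the part of the charge missing from the pool. Its growth between 4.00 min and 8.00 min, divided by the elapsed time and the mean E, gives a reading of 0.106 min⁻¹. This is the bleed constant, the fraction of E passing to J each minute, pseudo-first-order as long as dissolved L holds steady.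

Multiplied by E, with the north run's 16% standing in for this flask at the same equivalents, it gives a leak of 0.0169 min⁻¹ of the charge. In the north run, the opposite outcome needs X to fall by 6.8 percentage points between 4.00 min and 8.00 min, but X there reads 11% and then 13%, so in these scattered readings the feed stands below the leak. This reckoning lets the pool, read in the north run as 92.0%, shrink at the leak from 4.00 min on, with Z keeping its share of it, and so estimates that Z near 66% stands at 56.3% in this flask at 12 min.

The forecast, with E's loss “first order in E because L is constant”, gives 59% of Z as charged, 2.7 points above this reckoning, and 63% at 1.4 equiv.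

The flask gives 57.1% of Z, and the best charge, 1.40 equiv, gives 61.9%. At 12 min Z in this flask is made at 0.0319 of the rate at which it is used up, each step taken net. The flask's E of 15.5% puts the leak at 0.0164 min⁻¹, and J gains 0.0149 min⁻¹ of the charge between 6.00 min and 12.0 min.

    Z + D ⇌ L + E (K = 0.132, k = 0.0128 L mol⁻¹ s⁻¹)
    X + D ⇌ L + Z (K = 2.76, k = 0.0325 L mol⁻¹ s⁻¹)
    Q ⇌ L, rate k3*(cs3 - [L]) while solid is left; crystals form when [L] > cs3 (solubility = 0.160 M, k = 0.123 s⁻¹)
    L + E → J (k = 0.00919 L mol⁻¹ s⁻¹)

In the neighbour flask with 5.00 equiv of D, E stands at 31.1% at 12 min, and the bleed constant, with that E taken as holding over the whole time, gives an estimate of 39.6% of the charge in J. The computed J there is 42.1%.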